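The ratio I followed was the G made per minute over the pool of Q units that had left Q without reaching G. That pool is X plus Z.

| setting | east | south-west | west | spring | winter | autumn |
|---|---|---|---|---|---|---|
| Q | 0.25 mM | 1 mM | 0.50 mM | 0.50 mM | 0.50 mM | 0.50 mM |
| L | 0.90 mM | 0.90 mM | 0.90 mM | 0.900 mM | 0.900 mM | 0.900 mM |
| J | 2.5 µM | 2.5 µM | 5 µM | 2.5 µM | 2.5 µM | 2.5 µM |
| temperature | −35 °C | −15 °C | −35 °C |  | −30 °C | 0 °C |
| remark | run made earlier | run made earlier | run made earlier | at −30 °C until 2.5 min, from then on at 0 °C |  |  |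
| time |  |  |  | 8.0 min | 8.0 min | 8.0 min |

| run | time / min | G / % | Q / % |
|---|---|---|---|
| east | 0.333 | 0.8 | 90.6 |
| east | 1.00 | 0.7 | 75.7 |
| east | 1.50 | 4.7 | 64.9 |
| east | 2.50 | 11.4 | 48.0 |
| east | 4.00 | 21.3 | 28.8 |
| east | 5.00 | 28.4 | 21.4 |
| south-west | 0.200 | 0 | 83.2 |
| south-west | 0.333 | 0.4 | 70.8 |
| south-west | 0.500 | 0.9 | 60.4 |
| south-west | 1.00 | 7.2 | 34.8 |
| south-west | 1.33 | 9.7 | 21.4 |
| south-west | 2.50 | 19.0 | 5.3 |
| west | 0.417 | 0 | 80.3 |
| west | 0.667 | 6.3 | 67.6 |
| west | 1.33 | 12.4 | 45.2 |
| west | 2.50 | 27.2 | 21.6 |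
| west | 5.00 | 56.2 | 4.8 |

(readings scatter by 1 percentage point)

- percent here means Q units held: one Z counts as two
- steps under discussion: Q + X -> Z; Q + J -> J + X; L + J + X -> J + G

* which flask leads in amount of G, in percent of the Q charged ("all alike" within 1.5 percentage points) (spring / winter / autumn / all alike)
* how much G is there at the end, in percent of the Q charged: spring
* how much G is there at the end, in percent of the Q charged: winter
* how much G is there at the end, in percent of the Q charged: autumn

J is a catalyst, and in the east run L can fall by at most 27.8 % of its charge. So I froze both and treated the emptying of the pool as pseudo-first-order. Between 2.50 min and 5.00 min of the east run I read: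

drain rate = 0.150 min⁻¹

Any Z in the pool makes this reading low. The west run had twice the J and also twice the Q, and it read 0.270 min⁻¹, twice the east value. I took the drain to follow J, with Q as the other change.

Q gave the second clock. I read its fall as 0.294 min⁻¹ in the east run at −35 °C and 1.01 min⁻¹ in the south-west run at −15 °C. These two runs differ in Q as well, and I set that aside. On a log scale I put it at 0.400 min⁻¹ at −30 °C and 2.54 min⁻¹ at 0 °C.

Then I drew G in spring. The curve starts flat, as in the east run, which read 0.7 % of G at 1.00 min. At the change, 2.5 min, I reckoned: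

Q = 36.8 %, G = 11.8 %

After the change I gave Q a lifetime of about 0.394 min, and I let the pool drain at the frozen rate, read at −35 °C, up to 8.0 min:

G in spring = 61.3 %

The same two clocks gave 54.2 % for winter and 67.9 % for autumn. These figures count no Z, for I had no reading of it. My order put autumn first.

The forecast named autumn, with 63 % for spring, 51 % for winter and 68 % for autumn, saying “Q converts fast, about 16% is lost to Z”.

Spring led with 55.6 %, ahead of winter at 47.7 % and autumn at 47.1 %. At 8.00 min autumn held 49.9 % of Z and spring 37.0 %. In spring X fell from 28.1 % at 4.00 min to 7.40 % at 8.00 min. That is a net drain of X of 0.333 min⁻¹, which is 2.22 times my frozen 0.150 min⁻¹, a reading taken on a pool that counted Z as well.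

    Q + X → Z (k = 78.0 M⁻¹ s⁻¹, Ea = 47.0 kJ mol⁻¹)
    Q + J → J + X (k = 11000 M⁻¹ s⁻¹, Ea = 27.0 kJ mol⁻¹)
    L + J + X → J + G (k = 3.40 × 10⁶ M⁻² s⁻¹, Ea = 14.0 kJ mol⁻¹)
    (constants at 0 °C)

The neighbour of spring was charged with 0.54 mM of L. Scaling the frozen drain by 2.22 and by L gave 0.200 min⁻¹, and starting from the X of spring at 4.00 min I reckoned 12.6 % of X at 8.00 min. The computed neighbour held 17.5 % of X and 42.8 % of G.

(Readings and results come from a simulation with constants of no real substance, noise included.)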